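**Strategy.** Each half of the C2-symmetric target is a 4,4,8,10-tetramethyl octalin in which ring B (C5–C10) carries a methyl on C8 beside C9, the carbon that holds the C11–C11' bridge, and is anchored on quaternary C10. The route therefore inserts C8 together with its methyl between the C9 carbonyl and C7 of the five-membered ketone of the (S)-Hajos–Parrish ketone with diazoethane. This one operation creates ring B, the C8 methyl and a C9 ketone that later fixes the C8=C9 alkene as its enol triflate. The precursor is the commercial enantiopure hydrindenedione itself, whose quaternary carbon becomes C10. Two triflate-derived halves are finally joined through a vinyl group by hydroboration and B-alkyl Suzuki coupling.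

Key step: step 2

Assumption: atoms are numbered as in drimane (ring A = C1–C5 and C10, ring B = C5–C10, C10 methyl = β, bridge carbons C11 and C11'); the (S) centre of 1 maps onto C10 (S) of both halves, and the C8 configuration of 4–12 is immaterial for the target because C8 becomes sp2 in step 8.

**Route**

Step 1
Reactants: 2 N-ethyl-N-nitrosourea
Product: 3 diazoethane (cold dried toluene solution, used at once)
Conditions: 40% aq. KOH, toluene, −5 → 0 °C; organic layer decanted, dried over KOH pellets
Reagents that add atoms: none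
Why: Hydroxide cleaves the N-nitrosourea to the ethyl diazotate, which collapses to the diazoalkane and cyanate; this is the standard base-induced nitrosourea preparation of a diazoalkane and involves no stereocentre.

Step 2
Reactants: 1 (S)-Hajos–Parrish ketone; 3 diazoethane
Product: 5 (2R,8aS)-2,8a-dimethyl-3,4,8,8a-tetrahydronaphthalene-1,6(2H,7H)-dione (8α-methyl enedione), via 8β-methyl epimer 4 (not isolated)
Conditions: 3 (1.5 equiv, slow addition), Sc(OTf)3 (10 mol%), CH2Cl2/toluene, −78 → −40 °C; AcOH quench; then DBU (0.3 equiv), CH2Cl2, rt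
Reagents that add atoms: none
Why: This is a Lewis acid-catalysed diazoalkane–ketone homologation (Büchner–Curtius–Schlotterbeck, Tiffeneau–Demjanov type): the nucleophilic carbon of diazoethane adds to the Sc(OTf)3-activated C9 carbonyl, and in the resulting β-oxido diazonium ion C7 shifts to the former diazo carbon as N2 leaves, so that C8–C9 and C7–C8 are formed. Ring B is therefore closed by a 1,2-alkyl-shift ring expansion of the five-membered ring to a six-membered one, not by a cyclisation. The closest known cases are the Sc(OTf)3- or BF3-promoted ring expansions of 2-substituted cycloalkanones and of 17-oxo steroids, in which the less substituted α-carbon migrates. Chemoselectivity comes from the substrate: the saturated cyclopentanone carbonyl is strained and much more electrophilic than the conjugated C3 enone carbonyl, and the product is a 2,2,6-trisubstituted cyclohexanone that is too hindered to be homologated again. Regioselectivity comes from C10 being quaternary and bonded to the electron-poor enone β-carbon C5, which makes it sterically and electronically a poorer migrating group than the C7 methylene. The new C8 centre forms without reliable kinetic control and is then set thermodynamically: DBU epimerises it through the C8–C9 enolate to the equatorial 8α-methyl compound, which avoids the 1,3-diaxial clash with the axial C10 methyl present in epimer 4.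

Step 3
Reactants: 5 8α-methyl enedione
Product: 6 9,9-ethylenedioxy-8α,10β-dimethyl-Δ4-octalin-3-one
Conditions: TMSOCH2CH2OTMS (1.5 equiv), TMSOTf (5 mol%), CH2Cl2, −78 → −20 °C; pyridine quench
Reagents that add atoms: 1,2-bis(trimethylsilyloxy)ethane, C[Si](C)(C)OCCO[Si](C)(C)C
Why: Noyori ketalisation with a bis-silylated diol and catalytic TMSOTf converts saturated ketones into dioxolanes under aprotic conditions while conjugated enones are left alone, so only the C9 carbonyl is masked and C8 and C10 are not disturbed.

Step 4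
Reactants: 6 C9 ketal enone
Product: 8 9,9-ethylenedioxy-4,4,8α,10β-tetramethyl-Δ5-octalin-3-one, via 4-monomethyl ketone 7 (not isolated)
Conditions: KOtBu (3 equiv), tBuOH/THF, 0 °C → rt; MeI (4 equiv)
Reagents that add atoms: iodomethane, CI
Why: In this deconjugative α,α-dialkylation of a Δ4-3-ketone, KOtBu forms the extended dienolate, which is methylated at C4 twice (through 7) so that the alkene ends at C5=C6, while the ketal prevents enolisation toward C8; C4 carries two identical methyls and is no stereocentre.

Step 5
Reactants: 8 4,4-dimethyl Δ5-3-ketone ketal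
Product: 10 9,9-ethylenedioxy-4,4,8α,10β-tetramethyl-Δ5-octalin, via C3 hydrazone 9 (not isolated)
Conditions: N2H4·H2O (10 equiv), KOH (6 equiv), diethylene glycol, 130 °C; then distil to 200 °C
Reagents that add atoms: hydrazine (as hydrate), NN (its nitrogen stays only in intermediate 9)
Why: In the Wolff–Kishner reduction (Huang-Minlon procedure) hydrazone 9 forms at 130 °C and loses N2 under KOH at 200 °C to leave C3 as CH2, while the base-stable ketal and the C5=C6 bond (which cannot migrate past quaternary C4 and C10) are unaffected; no stereocentre is formed.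

Step 6
Reactants: 10 Δ5 olefin ketal
Product: 11 (2R,8aS)-2,5,5,8a-tetramethyl-3,5,6,7,8,8a-hexahydronaphthalen-1(2H)-one (Δ5-9-ketone)
Conditions: 2 M aq. HCl, THF, rt
Reagents that add atoms: water, O
Why: Acid-catalysed ketal hydrolysis is helped here by relief of the compression between the dioxolane and the C8 and C10 methyls, the isolated trisubstituted alkene is stable to dilute acid at room temperature, and the C8 methyl stays in its preferred equatorial orientation.

Step 7
Reactants: 11 Δ5-9-ketone
Product: 12 (2R,4aS,8aS)-2,5,5,8a-tetramethyloctahydronaphthalen-1(2H)-one (trans-decalone; 5α-H)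
Conditions: H2 (10 bar), 10% Pd/C, EtOAc/AcOH, rt → 40 °C
Reagents that add atoms: none
Why: Heterogeneous catalytic hydrogenation should add H2 syn to C5=C6 from the α-face, because the β-face is screened by the axial C10 methyl and the 4β-methyl, which sets C5 as 5α-H (S) and gives the trans-decalin, as known for 4,4-dimethyl Δ5-steroids and related octalins.

Step 8
Reactants: 12 trans-decalone
Product: 14 (4aS,8aS)-2,5,5,8a-tetramethyl-3,4,4a,5,6,7,8,8a-octahydronaphthalen-1-yl trifluoromethanesulfonate, via potassium enolate 13 (not isolated)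
Conditions: KN(SiMe3)2 (1.3 equiv), THF, −78 → 0 °C; PhNTf2 (1.3 equiv), −78 °C → rt
Reagents that add atoms: N-phenylbis(trifluoromethanesulfonimide), O=S(=O)(N(c1ccccc1)S(=O)(=O)C(F)(F)F)C(F)(F)F; potassium bis(trimethylsilyl)amide, C[Si](C)(C)[N-][Si](C)(C)C.[K+] (its potassium stays only in intermediate 13)
Why: In this enol triflate formation the C9 ketone can enolise only toward C8 because C10 is quaternary, so enolate 13 is a single regioisomer and O-sulfonylation fixes the C8=C9 double bond and removes the C8 stereocentre, as known for 2,2,6-trimethylcyclohexanone.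

Step 9
Reactants: 14 enol triflate; 15 tributyl(vinyl)stannane
Product: 16 (4aS,8aS)-1-ethenyl-2,5,5,8a-tetramethyl-3,4,4a,5,6,7,8,8a-octahydronaphthalene
Conditions: Pd2(dba)3 (2.5 mol%), AsPh3 (20 mol%), NMP, 60 °C
Reagents that add atoms: none
Why: Stille cross-coupling of an alkenyl triflate with a vinylstannane, run with the weakly donating AsPh3 ligand that speeds transmetalation onto crowded alkenylpalladium species, forms the C9–C11 bond; only sp2 centres react and C5 and C10 are untouched.

Step 10
Reactants: 16 vinyl diene; 14 enol triflate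
Product: 18 1,1'-(ethane-1,2-diyl)bis[(4aS,8aS)-2,5,5,8a-tetramethyl-3,4,4a,5,6,7,8,8a-octahydronaphthalene] (target), via alkyl-9-BBN borane 17 (not isolated)
Conditions: 9-BBN (1.2 equiv), THF, 0 → 40 °C; then 14 (0.9 equiv), Pd(dppf)Cl2 (10 mol%), AsPh3 (10 mol%), Cs2CO3 (3 equiv), DMF/H2O, 60 °C
Reagents that add atoms: 9-borabicyclo[3.3.1]nonane, B1C2CCCC1CCC2 (its boron and carbons stay only in intermediate 17)
Why: 9-BBN should hydroborate only the monosubstituted vinyl group with boron on the terminal carbon (the tetrasubstituted C8=C9 alkene is inert), and B-alkyl Suzuki–Miyaura coupling of the primary alkylborane 17 with a second molecule of 14 forms the C11'–C9' bond and completes the C9–CH2–CH2–C9' bridge, with C5, C10, C5' and C10' carried over unchanged.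

**Compound list**

1 | (S)-Hajos–Parrish ketone, (7aS)-7a-methyl-2,3,7,7a-tetrahydro-1H-indene-1,5(6H)-dione | C[C@]12CCC(=O)C=C1CCC2=O | starting material
2 | N-ethyl-N-nitrosourea | CCN(N=O)C(N)=O | starting material
3 | diazoethane | CC=[N+]=[N-] | intermediate
4 | (2S,8aS)-2,8a-dimethyl-3,4,8,8a-tetrahydronaphthalene-1,6(2H,7H)-dione (8β-methyl epimer of 5) | C[C@]12CCC(=O)C=C1CC[C@H](C)C2=O | intermediate (not isolated)
5 | (2R,8aS)-2,8a-dimethyl-3,4,8,8a-tetrahydronaphthalene-1,6(2H,7H)-dione (C9 ketone, 8α-methyl, ring A enone) | C[C@]12CCC(=O)C=C1CC[C@@H](C)C2=O | intermediate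
6 | 9,9-ethylenedioxy-8α,10β-dimethyl-Δ4-octalin-3-one (C9 1,3-dioxolane of 5) | C[C@]12CCC(=O)C=C1CC[C@@H](C)C23OCCO3 | intermediate
7 | 9,9-ethylenedioxy-4,8α,10β-trimethyl-Δ5-octalin-3-one (C4 configuration undefined) | C[C@]12CCC(=O)C(C)C1=CC[C@@H](C)C23OCCO3 | intermediate (not isolated)
8 | 9,9-ethylenedioxy-4,4,8α,10β-tetramethyl-Δ5-octalin-3-one | C[C@]12CCC(=O)C(C)(C)C1=CC[C@@H](C)C23OCCO3 | intermediate
9 | C3 hydrazone of 8 | C[C@]12CCC(=NN)C(C)(C)C1=CC[C@@H](C)C23OCCO3 | intermediate (not isolated)
10 | 9,9-ethylenedioxy-4,4,8α,10β-tetramethyl-Δ5-octalin | C[C@]12CCCC(C)(C)C1=CC[C@@H](C)C23OCCO3 | intermediate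
11 | (2R,8aS)-2,5,5,8a-tetramethyl-3,5,6,7,8,8a-hexahydronaphthalen-1(2H)-one | C[C@]12CCCC(C)(C)C1=CC[C@@H](C)C2=O | intermediate
12 | (2R,4aS,8aS)-2,5,5,8a-tetramethyloctahydronaphthalen-1(2H)-one (trans-fused, 5α-H, 8α-methyl, 10β-methyl) | C[C@]12CCCC(C)(C)[C@@H]1CC[C@@H](C)C2=O | intermediate
13 | potassium Δ8-enolate of 12 | CC1=C([O-])[C@@]2(C)CCCC(C)(C)[C@@H]2CC1.[K+] | intermediate (not isolated)
14 | (4aS,8aS)-2,5,5,8a-tetramethyl-3,4,4a,5,6,7,8,8a-octahydronaphthalen-1-yl trifluoromethanesulfonate | CC1=C(OS(=O)(=O)C(F)(F)F)[C@@]2(C)CCCC(C)(C)[C@@H]2CC1 | intermediate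
15 | tributyl(vinyl)stannane | C=C[Sn](CCCC)(CCCC)CCCC | starting material
16 | (4aS,8aS)-1-ethenyl-2,5,5,8a-tetramethyl-3,4,4a,5,6,7,8,8a-octahydronaphthalene | CC1=C(C=C)[C@@]2(C)CCCC(C)(C)[C@@H]2CC1 | intermediate
17 | 9-{2-[(4aS,8aS)-2,5,5,8a-tetramethyl-3,4,4a,5,6,7,8,8a-octahydronaphthalen-1-yl]ethyl}-9-borabicyclo[3.3.1]nonane | CC1=C(CCB2C3CCCC2CCC3)[C@@]2(C)CCCC(C)(C)[C@@H]2CC1 | intermediate (not isolated)
18 | 1,1'-(ethane-1,2-diyl)bis[(4aS,8aS)-2,5,5,8a-tetramethyl-3,4,4a,5,6,7,8,8a-octahydronaphthalene] | CC1=C(CCC2=C(C)CC[C@H]3C(C)(C)CCC[C@]23C)[C@@]2(C)CCCC(C)(C)[C@@H]2CC1 | target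

**Count and risks**

Total: 10 steps. Longest linear sequence: 10 steps (2 → 3 → 5 → 6 → 8 → 10 → 11 → 12 → 14 → 16 → 18); nine steps from 1.

Steps most likely to fail:

1. Step 2 (key step). The Lewis acid may be held by the more basic C3 enone oxygen, so that addition at C9 becomes slow and the diazoalkane is lost by acid-induced decomposition. Addition to the activated enone carbonyl, oxirane formation in place of the 1,2-shift, or partial migration of C10 would also lower the yield. Fallback (same two bonds, but a stabilised diazo compound, with insertion and methylation separated): from 1, ethyl diazoacetate with BF3·OEt2 in CH2Cl2 (0 °C → rt) should homologate the cyclopentanone with migration of C7 to give ethyl (8aS)-8a-methyl-1,6-dioxo-1,2,3,4,6,7,8,8a-octahydronaphthalene-2-carboxylate F1. K2CO3 and MeI in acetone should then methylate the doubly activated C8 to give ethyl (8aS)-2,8a-dimethyl-1,6-dioxo-1,2,3,4,6,7,8,8a-octahydronaphthalene-2-carboxylate F2. Heating F2 in 6 M HCl/AcOH should hydrolyse and decarboxylate it with thermodynamic protonation at C8, returning to the route at 5.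

2. Step 3. Steric compression at C9 (quaternary C10 on one side, the C8 methyl on the other) may stall dioxolane formation, and forcing the reaction by warming may start exchange at the C3 enone with double-bond migration. Fallback (redox masking in place of a ketal): from 5, LiAlH4 in THF should reduce both carbonyls to 8α,10β-dimethyl-Δ4-octalin-3,9-diol F3 (carbinol configurations immaterial). MnO2 in CH2Cl2 should reoxidise only the allylic C3 alcohol to 9-hydroxy-8α,10β-dimethyl-Δ4-octalin-3-one F4. KOtBu/MeI should then give 9-hydroxy-4,4,8α,10β-tetramethyl-Δ5-octalin-3-one F5, and Wolff–Kishner reduction should give 4,4,8α,10β-tetramethyl-Δ5-octalin-9-ol F6. Hydrogenation over Pd/C should give the trans-fused 4,4,8α,10β-tetramethyldecalin-9-ol F7, and Dess–Martin oxidation returns to the route at 12.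

3. Step 10. Transmetalation of the alkylborane onto the crowded alkenylpalladium (flanked by quaternary C10 and the C8 methyl) may be slow, so that β-hydride elimination, protodeboronation or hydrolysis of the triflate outrun C–C bond formation. Fallback (symmetrical C11–C11' bond formation in place of a cross-coupling): from 14, methoxycarbonylation (Pd(OAc)2, PPh3, CO, MeOH, Et3N, DMF) should give methyl (4aS,8aS)-2,5,5,8a-tetramethyl-3,4,4a,5,6,7,8,8a-octahydronaphthalene-1-carboxylate F8. Reduction with iBu2AlH should give the allylic alcohol drim-8-en-11-ol F9, and PBr3 should give 11-bromodrim-8-ene F10. Reductive homocoupling with Cp2TiCl (trivalent titanium, from catalytic Cp2TiCl2 and Mn powder in THF) should join the two primary allylic carbons head to head, since attack through C8 would create a quaternary centre, and returns to the route at 18.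

**Further compounds**

F1 | step 2 | ethyl (8aS)-8a-methyl-1,6-dioxo-1,2,3,4,6,7,8,8a-octahydronaphthalene-2-carboxylate | C[C@]12CCC(=O)C=C1CCC(C(=O)OCC)C2=O
F2 | step 2 | ethyl (8aS)-2,8a-dimethyl-1,6-dioxo-1,2,3,4,6,7,8,8a-octahydronaphthalene-2-carboxylate | C[C@]12CCC(=O)C=C1CCC(C)(C(=O)OCC)C2=O
F3 | step 3 | 8α,10β-dimethyl-Δ4-octalin-3,9-diol | C[C@]12CCC(O)C=C1CC[C@@H](C)C2O
F4 | step 3 | 9-hydroxy-8α,10β-dimethyl-Δ4-octalin-3-one | C[C@]12CCC(=O)C=C1CC[C@@H](C)C2O
F5 | step 3 | 9-hydroxy-4,4,8α,10β-tetramethyl-Δ5-octalin-3-one | C[C@]12CCC(=O)C(C)(C)C1=CC[C@@H](C)C2O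
F6 | step 3 | 4,4,8α,10β-tetramethyl-Δ5-octalin-9-ol | C[C@]12CCCC(C)(C)C1=CC[C@@H](C)C2O
F7 | step 3 | trans-4,4,8α,10β-tetramethyldecalin-9-ol (5α-H) | C[C@]12CCCC(C)(C)[C@@H]1CC[C@@H](C)C2O
F8 | step 10 | methyl (4aS,8aS)-2,5,5,8a-tetramethyl-3,4,4a,5,6,7,8,8a-octahydronaphthalene-1-carboxylate | CC1=C(C(=O)OC)[C@@]2(C)CCCC(C)(C)[C@@H]2CC1
F9 | step 10 | [(4aS,8aS)-2,5,5,8a-tetramethyl-3,4,4a,5,6,7,8,8a-octahydronaphthalen-1-yl]methanol (drim-8-en-11-ol) | CC1=C(CO)[C@@]2(C)CCCC(C)(C)[C@@H]2CC1
F10 | step 10 | (4aS,8aS)-1-(bromomethyl)-2,5,5,8a-tetramethyl-3,4,4a,5,6,7,8,8a-octahydronaphthalene (11-bromodrim-8-ene) | CC1=C(CBr)[C@@]2(C)CCCC(C)(C)[C@@H]2CC1
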